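**Retrosynthetic overview**
1. The anisate comes from acylating the 10β-allylic alcohol, which comes from 1,2-reduction of a C8=C9–C10=O enone.
2. The enone and the C5 tertiary OH come from β-elimination that unzips a C5–O–C8 ether bridge in a tricyclic 2,10-diketone. C1–CH3 comes from exo C-methylation of that bridged β-diketone.
3. Key step: the bridged tricycle comes from a furan-tethered enoldiazoketone by Rh-carbenoid cyclopropanation of the furan followed by divinylcyclopropane rearrangement. This forms C1–C5 and C8–C9.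
4. The enoldiazoketone comes from an aldehyde and diazoacetone. The aldehyde comes from an enantioselective Friedel–Crafts addition of 2-methylfuran to (E)-4-methylpent-2-enal, which sets C4; C4 then relays to C5, C1 and C10.
5. Ring order: the purchased furan is sacrificed; the cyclopentanone and the seven-membered ring (with the O-bridge) form together; the O-bridge is then opened.

Convention: daucane numbering is used throughout. C1 = C(CH3) at the ring fusion, C2 = ketone, C3 = CH2, C4 = CH(iPr), C5 = C–O at the ring fusion, C6 and C7 = CH2, C8 = C(CH3), C9, C10 = C–O. The α face is the face carrying the C5 oxygen.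
Assumption: the imidazolidinone shields the enal face as in the established pyrrole/indole series, so the (2R,5R) catalyst gives (R)-3. If the sense is opposite, the enantiomeric catalyst is used.

**Step 1**
Reactants: 1 2-methylfuran; 2 (E)-4-methylpent-2-enal
Product: 3 (3R)-4-methyl-3-(5-methylfuran-2-yl)pentanal
Conditions: (2R,5R)-5-benzyl-2-tert-butyl-3-methylimidazolidin-4-one·TFA (20 mol %), 1 (3 equiv), CH2Cl2/i-PrOH, −40 °C
Reagents that add atoms: none
Why: This is an iminium-catalysed enantioselective Friedel–Crafts conjugate addition in which the free α-position of the furan attacks the open face of the (E)-iminium ion, setting C4 (R).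

**Step 2**
Reactants: 4 pentane-2,4-dione
Product: 6 1-diazopropan-2-one (diazoacetone), via 3-diazopentane-2,4-dione 5 (not isolated)
Conditions: p-ABSA, Et3N, MeCN, 0 °C → rt, filter; then 1 M aq KOH, Et2O, 0 °C
Reagents that add atoms: 4-acetamidobenzenesulfonyl azide (p-ABSA), CC(=O)Nc1ccc(cc1)S(=O)(=O)N=[N+]=[N-]
Why: Regitz diazo transfer to the active methylene is followed by retro-Claisen deacetylation of the 2-diazo-1,3-diketone, and no stereocentre is involved.

**Step 3**
Reactants: 3 (3R)-4-methyl-3-(5-methylfuran-2-yl)pentanal; 6 1-diazopropan-2-one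
Product: 8 (6R)-3-diazo-7-methyl-6-(5-methylfuran-2-yl)octane-2,4-dione, via diazo aldol adduct 7 (not isolated)
Conditions: DBU (15 mol %), DMSO, rt; then IBX (1.5 equiv), rt
Reagents that add atoms: none
Why: DBU-catalysed aldol-type addition of the acyldiazomethane C–H to the aldehyde is followed by IBX oxidation in the same pot, which erases the carbinol centre and leaves the non-enolisable C4 centre untouched.

**Step 4**
Reactants: 8 (6R)-3-diazo-7-methyl-6-(5-methylfuran-2-yl)octane-2,4-dione
Product: 9 (6R)-2-(tert-butyldimethylsilyloxy)-3-diazo-7-methyl-6-(5-methylfuran-2-yl)oct-1-en-4-one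
Conditions: TBSOTf (1.2 equiv), Et3N (1.5 equiv), CH2Cl2, 0 °C
Reagents that add atoms: tert-butyldimethylsilyl triflate, CC(C)(C)[Si](C)(C)OS(=O)(=O)C(F)(F)F
Why: In this soft enolisation/silylation to an enoldiazoketone, the unhindered acetyl CH3 is deprotonated in preference to the CH2 next to the doubly branched C4.

**Step 5 (key step)**
Reactants: 9 (6R)-2-(tert-butyldimethylsilyloxy)-3-diazo-7-methyl-6-(5-methylfuran-2-yl)oct-1-en-4-one
Product: 11 (4R,5S,8R)-10-(tert-butyldimethylsilyloxy)-5,8-epoxy-15-nordauca-1(10),6-dien-2-one (O bridges C5 and C8; C4-iPr cis to the bridge O), via cis-divinylcyclopropane 10 (not isolated)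
Conditions: Rh2(O2C-n-C7H15)4 (1 mol %), hexanes, reflux, slow addition of 9 (final 0.01 M)
Reagents that add atoms: none
Why: In this intramolecular tandem cyclopropanation/Cope (divinylcyclopropane) rearrangement, a formal (4+3), the donor/acceptor vinylcarbenoid closes a bicyclo[3.1.0]hexan-2-one onto furan C5=C6, the tether forces the siloxyvinyl group and the remaining furan C=C to be cis so the [3,3] shift follows at once and makes the five- and seven-membered rings together, and C5 (with C8) is set by C4 because allylic strain puts C4–H next to C6–H and the iPr group on the furan-oxygen side.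

**Step 6**
Reactants: 11 (4R,5S,8R)-10-(tert-butyldimethylsilyloxy)-5,8-epoxy-15-nordauca-1(10),6-dien-2-one
Product: 12 (4R,5S,8S)-10-(tert-butyldimethylsilyloxy)-5,8-epoxy-15-nordauc-1(10)-en-2-one
Conditions: H2 (1 atm), 5 % Pd/C, EtOAc, rt
Reagents that add atoms: none
Why: Chemoselective catalytic hydrogenation saturates the strained cis-disubstituted C6=C7 bond, while the tetrasubstituted push–pull C1=C10 enol ether is inert and no stereocentre changes (the C8 descriptor changes by CIP priority only).

**Step 7**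
Reactants: 12 (4R,5S,8S)-10-(tert-butyldimethylsilyloxy)-5,8-epoxy-15-nordauc-1(10)-en-2-one
Product: 13 (1R,4R,5S,8S)-5,8-epoxydaucane-2,10-dione (C1-CH3, bridge O and C4-iPr all α)
Conditions: MeI (5 equiv), TBAF (1.05 equiv), THF, −20 → 0 °C
Reagents that add atoms: iodomethane, CI
Why: Fluoride unmasks the β-diketonate and soft MeI alkylates it at carbon (fluoride-mediated C-alkylation of a β-diketone) from the exo face, syn to the one-atom O-bridge and away from the C6–C7 bridge, setting C1 (R) with CH3 cis to oxygen.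

**Step 8**
Reactants: 13 (1R,4R,5S,8S)-5,8-epoxydaucane-2,10-dione
Product: 15 (1R,4R,5S)-5-hydroxydauc-8-ene-2,10-dione, via bis(trimethylsilyl) dienone 14 (not isolated)
Conditions: TMSOTf (3 equiv), Et3N (4 equiv), CH2Cl2, −78 → 0 °C; then 1 M HCl, THF, 0 °C → rt
Reagents that add atoms: trimethylsilyl triflate, C[Si](C)(C)OS(=O)(=O)C(F)(F)F (its Me3Si groups are present in 14 only)
Why: In this silylative β-elimination (retro-oxa-Michael), the C9=C10 enol silane expels the silyl-activated bridge oxygen from C8, fixing the alkene at C8=C9 and capping C5–O as a silyl ether so that no free alkoxide can trigger retro-aldol cleavage, and mild acid then removes both silyl groups without touching C1, C4 or C5.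

**Step 9**
Reactants: 15 (1R,4R,5S)-5-hydroxydauc-8-ene-2,10-dione
Product: 16 (1R,4R,5S,10R)-5,10-dihydroxydauc-8-en-2-one
Conditions: NaBH4 (1 equiv), CeCl3·7H2O (1.1 equiv), MeOH, −78 °C
Reagents that add atoms: none
Why: Luche 1,2-reduction takes the enone in preference to the C2 cyclopentanone, which is shielded on the α face by CH3, OH and iPr and on the β face by the seven-membered ring, and hydride enters C10 from the α face (syn to the C5–OH, anti to the C1–C2 bond in a Felkin-type arrangement) to give the 10β-alcohol (10R).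

**Step 10**
Reactants: 16 (1R,4R,5S,10R)-5,10-dihydroxydauc-8-en-2-one; 17 4-methoxybenzoyl chloride
Product: 18 (1R,4R,5S,10R)-5-hydroxy-2-oxodauc-8-en-10-yl 4-methoxybenzoate (CNP0246512.1)
Conditions: 17 (1.5 equiv), DMAP (0.2 equiv), pyridine, CH2Cl2, 0 °C → rt
Reagents that add atoms: none
Why: DMAP-catalysed acylation esterifies only the secondary allylic alcohol with retention at C10, because the hindered tertiary C5–OH does not react.

**Compound list**
1 | 2-methylfuran | Cc1ccco1 | starting material
2 | (E)-4-methylpent-2-enal | CC(C)/C=C/C=O | starting material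
3 | (3R)-4-methyl-3-(5-methylfuran-2-yl)pentanal | CC(C)[C@@H](CC=O)c1ccc(C)o1 | intermediate
4 | pentane-2,4-dione | CC(=O)CC(C)=O | starting material
5 | 3-diazopentane-2,4-dione | CC(=O)C(=[N+]=[N-])C(C)=O | intermediate
6 | 1-diazopropan-2-one | CC(=O)C=[N+]=[N-] | intermediate
7 | (6R)-3-diazo-4-hydroxy-7-methyl-6-(5-methylfuran-2-yl)octan-2-one (C4 epimers) | CC(=O)C(=[N+]=[N-])C(O)C[C@H](C(C)C)c1ccc(C)o1 | intermediate
8 | (6R)-3-diazo-7-methyl-6-(5-methylfuran-2-yl)octane-2,4-dione | CC(=O)C(=[N+]=[N-])C(=O)C[C@H](C(C)C)c1ccc(C)o1 | intermediate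
9 | (6R)-2-(tert-butyldimethylsilyloxy)-3-diazo-7-methyl-6-(5-methylfuran-2-yl)oct-1-en-4-one | C=C(O[Si](C)(C)C(C)(C)C)C(=[N+]=[N-])C(=O)C[C@H](C(C)C)c1ccc(C)o1 | intermediate
10 | cis-divinylcyclopropane: cyclopropane C1/C5/C6 fused to the cyclopentanone (C1–C5) and to the 2,3-dihydrofuran (C5–C6), with the 1-silyloxyvinyl group on C1 cis to the dihydrofuran C7=C8 | C=C(O[Si](C)(C)C(C)(C)C)[C@]12C(=O)C[C@H](C(C)C)[C@@]1(OC(C)=C3)[C@@H]23 | intermediate
11 | (4R,5S,8R)-10-(tert-butyldimethylsilyloxy)-5,8-epoxy-15-nordauca-1(10),6-dien-2-one | CC(C)(C)[Si](C)(C)OC1=C2C(=O)C[C@H](C(C)C)[C@@]2(O3)C=C[C@@]3(C)C1 | intermediate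
12 | (4R,5S,8S)-10-(tert-butyldimethylsilyloxy)-5,8-epoxy-15-nordauc-1(10)-en-2-one | CC(C)(C)[Si](C)(C)OC1=C2C(=O)C[C@H](C(C)C)[C@@]2(O3)CC[C@@]3(C)C1 | intermediate
13 | (1R,4R,5S,8S)-5,8-epoxydaucane-2,10-dione | O=C1C[C@]3(C)CC[C@]2(O3)[C@@H](C(C)C)CC(=O)[C@]12C | intermediate
14 | 2,5-bis(trimethylsilyloxy)dauca-2,8-dien-10-one (configuration at C1, C4 and C5 as in 13) | O=C1C=C(C)CC[C@]2(O[Si](C)(C)C)[C@@H](C(C)C)C=C(O[Si](C)(C)C)[C@]12C | intermediate
15 | (1R,4R,5S)-5-hydroxydauc-8-ene-2,10-dione | O=C1C=C(C)CC[C@]2(O)[C@@H](C(C)C)CC(=O)[C@]12C | intermediate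
16 | (1R,4R,5S,10R)-5,10-dihydroxydauc-8-en-2-one | O[C@@H]1C=C(C)CC[C@]2(O)[C@@H](C(C)C)CC(=O)[C@]12C | intermediate
17 | 4-methoxybenzoyl chloride | COc1ccc(cc1)C(=O)Cl | starting material
18 | (1R,4R,5S,10R)-5-hydroxy-2-oxodauc-8-en-10-yl 4-methoxybenzoate | COc1ccc(C(=O)O[C@@H]2C=C(C)CC[C@]3(O)[C@@H](C(C)C)CC(=O)[C@]23C)cc1 | target

**Totals**
Total step count: 10 (step 2 is the side preparation of 6).
Longest linear sequence: 9 (steps 1 and 3–10).

**Three steps most likely to fail**

Step 5. The oxabicyclic cyclopropane may unravel to a ring-opened dienone instead of undergoing the Cope shift, or the facial control from C4 may be weak. The fallback keeps the furan/three-carbon ring construction. It makes the C1–C10–C9 unit electrophilic from an epoxide that already carries C1–CH3. It sets out from 3 and returns at 13, replacing steps 2–7.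
- Wittig olefination of 3 with 3-(triphenylphosphoranylidene)butan-2-one gives (3E,6R)-3,7-dimethyl-6-(5-methylfuran-2-yl)oct-3-en-2-one F1.
- Nucleophilic epoxidation (t-BuOOH, DBU), which spares the furan, gives the two trans-epoxides. From these, 1-[(2S,3R)-2-methyl-3-[(2R)-3-methyl-2-(5-methylfuran-2-yl)butyl]oxiran-2-yl]ethan-1-one F2 is separated.
- TESOTf/Et3N converts F2 into the epoxy enol silane F3.
- Catalytic TESOTf in CH2Cl2 at −78 °C triggers the intramolecular (4+3) cycloaddition. The epoxide opens with inversion at C1 to give (1S,2R,4R,5S,8R)-5,8-epoxy-2-(triethylsilyloxy)dauc-6-en-10-one F4.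
- Hydrogenation over Pd/C gives the saturated silyl ether F5.
- HF·pyridine gives (1S,2R,4R,5S,8S)-5,8-epoxy-2-hydroxydaucan-10-one F6, and Dess–Martin oxidation delivers 13.

Step 8. Risks are over-silylation of the enone, or retro-aldol loss of the C1–C5 bond in the β-hydroxy-1,3-diketone. The fallback treats the bridge as an ether instead of relying on enolisation. It sets out from 13 and returns at 15.
- TMSI (from TMSCl and NaI in MeCN) cleaves the ether by ionisation at the more stabilised C8, giving (1R,4R,5S)-8-iodo-5-(trimethylsilyloxy)daucane-2,10-dione F7.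
- DBU removes HI towards the acidic C9–H while C5–O stays silylated, giving (1R,4R,5S)-5-(trimethylsilyloxy)dauc-8-ene-2,10-dione F8.
- Dilute HCl in THF then gives 15.

Step 9. The facial selectivity at C10 is hard to predict in the flexible cis-fused enone. If hydride comes from the β face, the product is (1R,4R,5S,10S)-5,10-dihydroxydauc-8-en-2-one F9. The fallback sets out from 15 and returns at 18. F9 is esterified with inversion under Mitsunobu conditions (4-methoxybenzoic acid, PPh3, DIAD, toluene), which replaces step 10 and gives the 10R ester directly.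

**Further compounds**
F1 | step 5 | (3E,6R)-3,7-dimethyl-6-(5-methylfuran-2-yl)oct-3-en-2-one | CC(=O)/C(C)=C/C[C@H](C(C)C)c1ccc(C)o1
F2 | step 5 | 1-[(2S,3R)-2-methyl-3-[(2R)-3-methyl-2-(5-methylfuran-2-yl)butyl]oxiran-2-yl]ethan-1-one | CC(=O)[C@@]1(C)O[C@@H]1C[C@H](C(C)C)c1ccc(C)o1
F3 | step 5 | epoxy enol silane (triethylsilyl enol ether of F2 at the acetyl CH3) | C=C(O[Si](CC)(CC)CC)[C@@]1(C)O[C@@H]1C[C@H](C(C)C)c1ccc(C)o1
F4 | step 5 | (1S,2R,4R,5S,8R)-5,8-epoxy-2-(triethylsilyloxy)dauc-6-en-10-one | O=C1C[C@]3(C)C=C[C@]2(O3)[C@@H](C(C)C)C[C@@H](O[Si](CC)(CC)CC)[C@]12C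
F5 | step 5 | saturated silyl ether, (1S,2R,4R,5S,8S)-5,8-epoxy-2-(triethylsilyloxy)daucan-10-one | O=C1C[C@]3(C)CC[C@]2(O3)[C@@H](C(C)C)C[C@@H](O[Si](CC)(CC)CC)[C@]12C
F6 | step 5 | (1S,2R,4R,5S,8S)-5,8-epoxy-2-hydroxydaucan-10-one | O=C1C[C@]3(C)CC[C@]2(O3)[C@@H](C(C)C)C[C@@H](O)[C@]12C
F7 | step 8 | (1R,4R,5S)-8-iodo-5-(trimethylsilyloxy)daucane-2,10-dione (C8 epimers) | O=C1CC(C)(I)CC[C@]2(O[Si](C)(C)C)[C@@H](C(C)C)CC(=O)[C@]12C
F8 | step 8 | (1R,4R,5S)-5-(trimethylsilyloxy)dauc-8-ene-2,10-dione | O=C1C=C(C)CC[C@]2(O[Si](C)(C)C)[C@@H](C(C)C)CC(=O)[C@]12C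
F9 | step 9 | (1R,4R,5S,10S)-5,10-dihydroxydauc-8-en-2-one | O[C@H]1C=C(C)CC[C@]2(O)[C@@H](C(C)C)CC(=O)[C@]12C
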